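## Structural features

The target (19) is a tetralin (ring A aromatic, ring B saturated) bonded through C4 of ring B to C1' of a naphthalene (ring C carries the junction, ring D is fused to it). Ring A has a methoxy group at C5, directly beside the C4 methine. Ring C has a free hydroxyl at C4', para to C1', and ring D has a methoxy group at C5', peri to that hydroxyl. The two stereocentres, C1 (secondary benzylic carbinol) and C4 (diaryl methine), are both S. They are not adjacent but stand 1,4 across ring B, with hydroxyl and naphthyl cis. The benzylic C1 alcohol ionizes in acid, the electron-rich 8-methoxy-1-naphthol unit oxidizes easily, and C4–H is doubly benzylic. The real difficulty is the congested C4–C1' bond, a stereogenic sp3 carbon wedged between the C5 methoxy group and the peri C8'–H, which must be made in one absolute configuration. A second difficulty is telling the two peri oxygens apart (free OH on C4', methyl ether on C5'). The key step exploits ring C: C1' and C4'–OH are para, which is the pattern a 2-substituted furan leaves (furan C2 becomes C1', the furan oxygen becomes the C4' hydroxyl) once ring D has been added as a benzyne and the oxygen bridge opened. A boron substituent on that benzyne steers the regiochemistry and afterwards becomes the C5' oxygen.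

## Logic of the disconnections

19 ⇒ 18. The C1–H bond is cut, returning the carbinol to a carbonyl group. The benzylic alcohol is the most acid-labile function and must come last; a carbonyl at C1 can be masked through the organometallic and acidic steps. The forward step must deliver hydride to the face opposite the C4 substituent and give 1S.

18 ⇒ 16. Ring C is taken back from the naphthol to the oxygen-bridged dihydro form: the C4'–O–H oxygen is reconnected to C1', and the C1 carbonyl returns to its dioxolane. This makes ring C reachable by cycloaddition and keeps the C4' oxygen locked while the C5' oxygen is methylated. The forward step needs heterolysis only at the tertiary C1'–O bond, without migration of the tetralin substituent.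

16 ⇒ 15 ⇒ 14. The O–CH3 bond and then the C5'–O bond are cut, so that C5' carries boron. Boron is the regiochemical director of the cycloaddition and is converted cleanly into oxygen. The forward oxidation and methylation must leave the strained bridge and the dioxolane intact.

14 ⇒ 7 + 11 (through 13). The C1'–C8a' and C4'–C4a' bonds are cut, which removes ring D as an aryne and leaves the furan of 7. This is the largest simplification: two skeletal bonds and one ring in a single convergent step. The forward step needs the substituted furan carbon to bond to the aryne carbon remote from boron, and the carbonyl group to be masked against the magnesium reagent.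

7 ⇒ 6 ⇒ 2 + 3. The dioxolane is removed, then the C4–C(furan) bond is cut. It is the only carbon–carbon bond at the C4 stereocentre, so forming it enantioselectively fixes the absolute configuration of the whole route. The forward step must turn racemic 2 into one enantiomer of 6.

2 ⇒ 1. The C4–Br bond is cut. C4 is the benzylic position of a commercial tetralone, so the handle comes from one radical substitution; it must select C4 over C2 and over the ring.

11 ⇒ 10 ⇒ 8. The O–S bond and then the C–B bond are cut, leading to a symmetric diiodophenol. Symmetry removes any regiochemical question: whichever iodine is exchanged, boron ends ortho to oxygen and the remaining iodine sits on the other side. The forward step needs mono-exchange only.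

## Other disconnections considered

Alternative 1: The cut is through C1–C2 and C3–C4 of ring B. It leaves the o-benzylbenzaldehyde A1 (formyl carbon = C1, diarylmethane CH2 = C4) and the two-carbon dienophile A2.
- Forward step: excitation of A1 at 365 nm, 1,5-hydrogen transfer from the CH2 group to the carbonyl oxygen, an (E,E)-hydroxy-o-quinodimethane held on a Ti(OiPr)4/TADDOL template, and endo [4+2] addition of A2 to give the all-cis sulfonyl tetralol A3. Reductive desulfonylation and hydrogenolysis of the benzyl ether would then lead to 19.
- In its favour: ring B, both stereocentres and their cis relation arise in one step from achiral partners. The carbinol appears at the right oxidation level. The naphthalene enters as a finished unit with its peri oxygens already differentiated.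
- Against it here: the titanium template is best established for aldehydes with a donor next to the formyl group and for dienophiles with a carbonyl oxygen. A1 has its methoxy group beside the benzylic carbon and A2 is a weak donor, so the basis for enantiocontrol is thin. The alkoxynaphthalene of A1 has a lower triplet energy than the aryl aldehyde and could drain the excited state before hydrogen transfer. The dienol geometry at the naphthyl-bearing terminus, which decides cis or trans, is under steric pressure from the flanking methoxy group. The sulfone of A3 is β to a free hydroxyl, so reductive removal competes with β-elimination.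
- Comparison: on stereochemical economy Alternative 1 is the better plan (two centres in one step, no late diastereoselective reduction), and in convergence it is the equal of the chosen plan. Mechanistically the chosen route uses ground-state steps with a regiochemical control element whose role is understood, whereas here both the photophysics and the source of induction are uncertain. Step counts are close (roughly five steps to A1, then three), so neither wins on length.

Alternative 2: The cut removes three bonds of ring A (C4a–C8a, C5–C6, C7–C8). It leaves the acyclic 1,7-diyne A4, which carries both stereocentres, and A5.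
- Forward step: [Rh(cod)2]BF4/BINAP-mediated oxidative coupling of the two tethered alkynes (closing ring B as a rhodacyclopentadiene), insertion of A5 and reductive elimination to the arene A6. Fluoride would then remove both silyl groups to give 19.
- In its favour: the regiochemistry of ring A is fixed by the tether, since the methoxy-bearing alkyne carbon can only become C5. Both stereocentres are set beforehand in the open chain under reagent control. The end game is neutral and consists of one deprotection, which is better than the acid step and late reduction of the chosen plan for functional-group risk.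
- Against it here: A4 is long to make and delicate. Its C4 is propargylic and naphthylic, so base can isomerize it to an allene and erase the centre, and the methoxyalkyne hydrolyses readily. The chiral ligand has no stereocentre to create. A5 must outcompete self-trimerization of the diyne. Ring A, which comes with commercial material in the chosen route, is built from scratch.
- Comparison: structurally it spends the key step on the least demanding ring. Mechanistically the metallacycle chemistry is as well founded as the aryne cycloaddition and cleaner in regiochemistry, so it is equal or slightly better on that count. On step economy it is clearly worse.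

Alternative 3: The cut is through C1–C8a and C4–C4a of ring B. It leaves the aryne precursor A7 and the naphthylfuran A8. This is the same reaction class as the chosen key step, but here the furan supplies C1–C4 of ring B and its oxygen becomes the C1 hydroxyl.
- Forward step: CsF releases the methoxy-aryne from A7, and [4+2] addition across the furan of A8 gives the bridged adduct A9. Hydrogenation of the C2=C3 bond and hydrogenolysis of the tertiary dibenzylic C4–O bond (with loss of the benzyl ether) would give 19, provided C–O is replaced by C–H with inversion.
- In its favour: it is the shortest plan (A8 by one cross-coupling, then two or three steps), so its step economy is better than that of the chosen route. Fluoride-triggered aryne release is milder than a Grignard trigger and needs no boron relay. The bridge ties C1 and C4 together, so their relative configuration could follow from one stereospecific hydrogenolysis.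
- Against it here: A9 would form as a racemate with nothing to control absolute configuration. The required regiochemistry puts the naphthyl-bearing bridgehead next to the methoxy-bearing ring carbon, the most hindered contact, and relies only on polarization of the aryne. Hydrogenolysis must stop at the tertiary C–O bond without cleaving the secondary benzylic C1–O bond it uncovers, and retention instead of inversion would give the trans isomer. A9 is also prone to acid isomerization to a naphthol.
- Comparison: structurally it uses the bridge oxygen more directly than the chosen plan and is equal in convergence. Mechanistically the pericyclic event is the same and equally precedented, but the chosen plan has an explicit regiochemical director and an enantioselective step, and this one has neither. On step count the alternative is better.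

Key step: step 6

Remarks on the chemistry:
- The borylbenzyne is released from the 2-iodo-6-boryl triflate 11. Its isomer with iodine between oxygen and boron would give the same aryne, but would need iodination of 3-borylphenol at its most hindered ortho position, which cannot be defended; 11 follows from symmetric 8 without any regiochemical choice.
- 14, 15, 16 and 17 are expected as mixtures of two diastereomers that differ only in the sense of the oxygen bridge; one is drawn, and both converge in step 9.
- The sense of induction of the pybox ligand in step 2 cannot be predicted with confidence; the ligand enantiomer that delivers 4R is to be used.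

## Route

Step 1
Reactants: 1 5-methoxy-3,4-dihydronaphthalen-1(2H)-one (5-methoxy-1-tetralone)
Product: 2 racemic 4-bromo-5-methoxy-3,4-dihydronaphthalen-1(2H)-one
Conditions: NBS (1.05 equiv), AIBN (cat.), PhCF3, 80 °C; used crude
Reagents that add atoms: N-bromosuccinimide, O=C1CCC(=O)N1Br
Why: Wohl–Ziegler radical bromination; the C4 hydrogens are benzylic and flanked by the donor methoxy group, so bromine-atom abstraction is fastest there, while the carbonyl group deactivates the ring toward electrophilic bromination and C2 reacts only by the ionic enol pathway that a low HBr level suppresses. The product is racemic, which step 2 tolerates, and is used at once because it loses HBr easily.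

Step 2
Reactants: 2 racemic 4-bromo-5-methoxy-3,4-dihydronaphthalen-1(2H)-one; 3 furan
Product: 6 (4R)-4-(furan-2-yl)-5-methoxy-3,4-dihydronaphthalen-1(2H)-one, via 2-furyllithium 4 (not isolated), via 2-furylzinc chloride 5 (not isolated)
Conditions: 3, n-BuLi, THF, 0 °C; ZnCl2, 0 °C → rt; then 2, NiCl2(dme) (10 mol %), iPr-pybox (13 mol %, enantiomer chosen for 4R), DMA/THF, −20 °C
Reagents that add atoms: none
Why: Stereoconvergent nickel-catalysed Negishi cross-coupling of a racemic secondary benzylic bromide with an arylzinc reagent made by C2-lithiation of furan and transmetalation. Halogen abstraction turns both enantiomers of 2 into the same planar benzylic radical, which the chiral pybox–nickel aryl complex captures before reductive elimination, so the C4 stereocentre is set by the ligand (catalyst control). The ketone is inert to the arylzinc at this temperature.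

Step 3
Reactants: 6 (4R)-4-(furan-2-yl)-5-methoxy-3,4-dihydronaphthalen-1(2H)-one
Product: 7 (4'R)-4'-(furan-2-yl)-5'-methoxy-3',4'-dihydro-2'H-spiro[1,3-dioxolane-2,1'-naphthalene]
Conditions: HOCH2CH2OH, TsOH·H2O (cat.), PhH, reflux (Dean–Stark)
Reagents that add atoms: ethylene glycol, OCCO
Why: Acid-catalysed ketalization with azeotropic removal of water; the dioxolane shields the carbonyl group from the Grignard reagent of step 6 and removes the carbonyl-assisted acidity of C4–H. The C4 centre is not involved, and a 2-alkylfuran tolerates catalytic sulfonic acid in a non-nucleophilic solvent.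

Step 4
Reactants: 8 2,6-diiodophenol
Product: 10 2-iodo-6-(4,4,5,5-tetramethyl-1,3,2-dioxaborolan-2-yl)phenol, via magnesiated phenoxide 9 (not isolated)
Conditions: MeMgCl (1.0 equiv), THF, −20 °C; iPrMgCl·LiCl (1.1 equiv), −20 → 0 °C; iPrOBpin, −20 °C → rt; aq. NH4Cl
Reagents that add atoms: 2-isopropoxy-4,4,5,5-tetramethyl-1,3,2-dioxaborolane, CC(C)OB1OC(C)(C)C(C)(C)O1
Why: Iodine–magnesium exchange on a magnesium iodophenoxide in the presence of LiCl, followed by electrophilic borylation of the arylmagnesium. After deprotonation one of the two equivalent iodines is exchanged, and the resulting doubly metalated species resists a second exchange. The symmetry of 8 leaves no regiochemical choice.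

Step 5
Reactants: 10 2-iodo-6-(4,4,5,5-tetramethyl-1,3,2-dioxaborolan-2-yl)phenol
Product: 11 2-iodo-6-(4,4,5,5-tetramethyl-1,3,2-dioxaborolan-2-yl)phenyl trifluoromethanesulfonate
Conditions: Tf2O, pyridine, CH2Cl2, 0 °C
Reagents that add atoms: trifluoromethanesulfonic anhydride, O=S(=O)(OS(=O)(=O)C(F)(F)F)C(F)(F)F
Why: O-Sulfonylation of a phenol with triflic anhydride and an amine base; the pinacol boronate and the aryl iodide are inert, and ortho-boryl aryl triflates are stable, isolable compounds.

Step 6
Reactants: 7 (4'R)-4'-(furan-2-yl)-5'-methoxy-3',4'-dihydro-2'H-spiro[1,3-dioxolane-2,1'-naphthalene]; 11 2-iodo-6-(4,4,5,5-tetramethyl-1,3,2-dioxaborolan-2-yl)phenyl trifluoromethanesulfonate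
Product: 14 2-{(1R,4R)-1-[(4'R)-5'-methoxy-3',4'-dihydro-2'H-spiro[1,3-dioxolane-2,1'-naphthalen]-4'-yl]-1,4-dihydro-1,4-epoxynaphthalen-5-yl}-4,4,5,5-tetramethyl-1,3,2-dioxaborolane (drawn bridge isomer; its (1S,4S) bridge diastereomer forms alongside), via arylmagnesium chloride 12 (not isolated), via 3-(pinacolboryl)benzyne 13 (not isolated)
Conditions: 7 (1 equiv), 11 (2.5 equiv), iPrMgCl·LiCl (2.6 equiv, slow addition), Et2O, −78 °C → rt
Reagents that add atoms: none
Why: Iodine–magnesium exchange on 11 at −78 °C gives 12, which expels triflate from the neighbouring carbon to give aryne 13; exchange on the electron-poor iodide is far faster than attack of the Grignard reagent on boron, so the boronate survives. 13 is trapped by the furan of 7 in a concerted, asynchronous aryne Diels–Alder reaction, and the closest known reaction type is the distal-selective cycloaddition of 3-borylbenzynes with 2-substituted furans. Ring C is closed by this intermolecular [4+2] cycloaddition: C1'–C8a' and C4'–C4a' form suprafacially on the diene and the furan oxygen becomes the bridge. The two new bridgehead centres are fixed relative to each other by the geometry of the bicycle; their sense relative to C4 depends on which furan face is attacked, which is not controlled and need not be, because both centres vanish on aromatization in step 9. The selectivity that matters is regiochemical: the furan carbon bearing the tetralin must bond to the aryne carbon remote from boron. This is secured by the bulky pinacolboryl group next to the triple bond and the distortion it imposes on the aryne, which send the unsubstituted furan terminus to the neighbouring carbon, and by the large secondary substituent on the furan. The dioxolane keeps the carbonyl group away from the magnesium species and the C4 centre is untouched. 11 and the Grignard reagent are used in excess because 7 is the valuable partner.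

Step 7
Reactants: 14 the boryl cycloadduct
Product: 15 (1R,4R)-1-[(4'R)-5'-methoxy-3',4'-dihydro-2'H-spiro[1,3-dioxolane-2,1'-naphthalen]-4'-yl]-1,4-dihydro-1,4-epoxynaphthalen-5-ol (drawn bridge isomer)
Conditions: NaBO3·4H2O, THF/H2O (1:1), rt
Reagents that add atoms: sodium perborate, [Na+].[Na+].O[B-]1(O)OO[B-](O)(O)OO1
Why: Oxidation of an arylboronic ester to the phenol by perborate (aryl 1,2-shift from boron to peroxide oxygen, then hydrolysis); the mild, weakly basic medium leaves the strained bridge alkene, the dioxolane and the bridgehead ethers alone.

Step 8
Reactants: 15 the bridged phenol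
Product: 16 (4'R)-5'-methoxy-4'-[(1R,4R)-5-methoxy-1,4-dihydro-1,4-epoxynaphthalen-1-yl]-3',4'-dihydro-2'H-spiro[1,3-dioxolane-2,1'-naphthalene] (drawn bridge isomer)
Conditions: MeI, K2CO3, DMF, rt
Reagents that add atoms: iodomethane, CI
Why: Williamson O-methylation of the phenoxide; carrying it out while the future C4' oxygen is still locked in the bridge is what differentiates the two peri oxygens of the naphthalene.

Step 9
Reactants: 16 the bridged methyl ether
Product: 18 (4S)-4-(4-hydroxy-5-methoxynaphthalen-1-yl)-5-methoxy-3,4-dihydronaphthalen-1(2H)-one, via bridged ketone 17 (not isolated)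
Conditions: 3 M aq. HCl, THF, 50 °C, under Ar
Reagents that add atoms: water, O
Why: Acid-catalysed isomerization of a 1-alkyl-1,4-epoxy-1,4-dihydronaphthalene to a 4-alkyl-1-naphthol, combined with ketal hydrolysis. The dioxolane hydrolyses first (17); protonation of the bridge oxygen and heterolysis of the tertiary, allylic and benzylic C1'–O bond then give a cation that aromatizes by hydride shift from C4' to C3' and enolization, leaving the hydroxyl on C4'. Both bridge diastereomers converge and C4 takes no part.

Step 10
Reactants: 18 (4S)-4-(4-hydroxy-5-methoxynaphthalen-1-yl)-5-methoxy-3,4-dihydronaphthalen-1(2H)-one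
Product: 19 (1S,4S)-4-(4-hydroxy-5-methoxynaphthalen-1-yl)-5-methoxy-1,2,3,4-tetrahydronaphthalen-1-ol
Conditions: RuCl[(S,S)-TsDPEN](p-cymene) (2 mol %), HCO2H/Et3N (5:2), DMF, rt
Reagents that add atoms: none
Why: Noyori-type asymmetric transfer hydrogenation of an aryl ketone; the (S,S)-catalyst delivers hydride to the face that gives the 1S carbinol. This is also the face anti to the C4 naphthyl group, which is pseudoaxial because of the peri C5 methoxy group, so catalyst and substrate preferences should be matched and give the cis-(1S,4S) product. The near-neutral medium spares the benzylic alcohol and the naphthol.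

## Compound list

1 | 5-methoxy-3,4-dihydronaphthalen-1(2H)-one | COc1cccc2c1CCCC2=O | starting material
2 | racemic 4-bromo-5-methoxy-3,4-dihydronaphthalen-1(2H)-one | COc1cccc2c1C(Br)CCC2=O | intermediate
3 | furan | c1ccoc1 | starting material
4 | 2-furyllithium | [Li]c1ccco1 | intermediate (not isolated)
5 | 2-furylzinc chloride | Cl[Zn]c1ccco1 | intermediate (not isolated)
6 | (4R)-4-(furan-2-yl)-5-methoxy-3,4-dihydronaphthalen-1(2H)-one | COc1cccc2c1[C@H](c1ccco1)CCC2=O | intermediate
7 | (4'R)-4'-(furan-2-yl)-5'-methoxy-3',4'-dihydro-2'H-spiro[1,3-dioxolane-2,1'-naphthalene] | COc1cccc2c1[C@H](c1ccco1)CCC21OCCO1 | intermediate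
8 | 2,6-diiodophenol | Oc1c(I)cccc1I | starting material
9 | chloromagnesium 2-(chloromagnesio)-6-iodophenoxide | Cl[Mg]Oc1c(I)cccc1[Mg]Cl | intermediate (not isolated)
10 | 2-iodo-6-(4,4,5,5-tetramethyl-1,3,2-dioxaborolan-2-yl)phenol | CC1(C)OB(OC1(C)C)c1cccc(I)c1O | intermediate
11 | 2-iodo-6-(4,4,5,5-tetramethyl-1,3,2-dioxaborolan-2-yl)phenyl trifluoromethanesulfonate | CC1(C)OB(OC1(C)C)c1cccc(I)c1OS(=O)(=O)C(F)(F)F | intermediate
12 | 3-(pinacolboryl)-2-(triflyloxy)phenylmagnesium chloride | CC1(C)OB(OC1(C)C)c1cccc([Mg]Cl)c1OS(=O)(=O)C(F)(F)F | intermediate (not isolated)
13 | 3-(4,4,5,5-tetramethyl-1,3,2-dioxaborolan-2-yl)benzyne | CC1(C)OB(OC1(C)C)C1=CC=CC#C1 | intermediate (not isolated)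
14 | 2-{(1R,4R)-1-[(4'R)-5'-methoxy-3',4'-dihydro-2'H-spiro[1,3-dioxolane-2,1'-naphthalen]-4'-yl]-1,4-dihydro-1,4-epoxynaphthalen-5-yl}-4,4,5,5-tetramethyl-1,3,2-dioxaborolane (drawn bridge isomer) | COc1cccc2c1[C@H]([C@@]13C=C[C@@H](O1)c1c(B4OC(C)(C)C(C)(C)O4)cccc13)CCC21OCCO1 | intermediate
15 | (1R,4R)-1-[(4'R)-5'-methoxy-3',4'-dihydro-2'H-spiro[1,3-dioxolane-2,1'-naphthalen]-4'-yl]-1,4-dihydro-1,4-epoxynaphthalen-5-ol (drawn bridge isomer) | COc1cccc2c1[C@H]([C@@]13C=C[C@@H](O1)c1c(O)cccc13)CCC21OCCO1 | intermediate
16 | (4'R)-5'-methoxy-4'-[(1R,4R)-5-methoxy-1,4-dihydro-1,4-epoxynaphthalen-1-yl]-3',4'-dihydro-2'H-spiro[1,3-dioxolane-2,1'-naphthalene] (drawn bridge isomer) | COc1cccc2c1[C@H]([C@@]13C=C[C@@H](O1)c1c(OC)cccc13)CCC21OCCO1 | intermediate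
17 | (4R)-5-methoxy-4-[(1R,4R)-5-methoxy-1,4-dihydro-1,4-epoxynaphthalen-1-yl]-3,4-dihydronaphthalen-1(2H)-one (drawn bridge isomer) | COc1cccc2c1[C@H]([C@@]13C=C[C@@H](O1)c1c(OC)cccc13)CCC2=O | intermediate (not isolated)
18 | (4S)-4-(4-hydroxy-5-methoxynaphthalen-1-yl)-5-methoxy-3,4-dihydronaphthalen-1(2H)-one | COc1cccc2c1[C@H](c1ccc(O)c3c(OC)cccc13)CCC2=O | intermediate
19 | (1S,4S)-4-(4-hydroxy-5-methoxynaphthalen-1-yl)-5-methoxy-1,2,3,4-tetrahydronaphthalen-1-ol | COc1cccc2c1[C@H](c1ccc(O)c3c(OC)cccc13)CC[C@@H]2O | target

## Step count and least certain steps

Total: 10 steps. Longest linear sequence: 8 steps (steps 1, 2, 3, 6, 7, 8, 9, 10 from 1); the aryne branch from 8 joins after 2 steps.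

Step 6 (key step). The most likely failure is loss of the aryne along paths that bypass the furan (addition of the Grignard reagent or of 12 to 13, or attack on boron) while 7 is the limiting partner. Leakage to the proximal regioisomer is the second concern.
- Fallback: drop the cycloaddition and attach the finished naphthalene by electrophilic substitution, accepting a racemate that the last step resolves.
- It sets out from 2: Friedel–Crafts alkylation of commercial 8-methoxynaphthalen-1-ol F1 at its C4 (para to the hydroxyl) by the benzylic cation from 2 in hexafluoroisopropanol should give racemic 4-(4-hydroxy-5-methoxynaphthalen-1-yl)-5-methoxy-3,4-dihydronaphthalen-1(2H)-one F2.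
- Under the conditions of step 10 the catalyst should reduce both enantiomers to the 1S carbinol, giving 19 from the 4S half and the separable trans diastereomer (1S,4R)-4-(4-hydroxy-5-methoxynaphthalen-1-yl)-5-methoxy-1,2,3,4-tetrahydronaphthalen-1-ol F3 from the 4R half.
- The fallback rejoins the route at 19, at the cost of half the material.

Step 2. The likely failures are loss of HBr from 2 (with aromatization) before the nickel catalyst can engage it, uncatalysed racemic substitution, and weak enantioselection with a heteroarylzinc partner on a cyclic bromide.
- Fallback: give up asymmetric catalysis and resolve.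
- It sets out from 2 and 3: ZnCl2-catalysed Friedel–Crafts alkylation of excess furan by 2 in CH2Cl2 at 0 °C should give racemic 4-(furan-2-yl)-5-methoxy-3,4-dihydronaphthalen-1(2H)-one F4.
- Preparative chromatography on a chiral stationary phase then supplies the R enantiomer, rejoining the route at 6.

Step 9. Possible failures are heterolysis at the other bridgehead followed by 1,2-shift of the tetralin group (an isomeric naphthol), a hydride shift from C4 into the cation that would erode the stereocentre, and acid-promoted oligomerization or oxidation of the electron-rich naphthol.
- Fallback: replace Brønsted-acid ionization by a metal-catalysed isomerization under neutral conditions. In such a process only the hydrogen-bearing bridgehead can become the carbonyl carbon, by C–O insertion and β-hydride elimination.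
- It sets out from 16: [RuCl2(CO)3]2 (cat.) in ClCH2CH2Cl at 60 °C should give (4'S)-4'-(4-hydroxy-5-methoxynaphthalen-1-yl)-5'-methoxy-3',4'-dihydro-2'H-spiro[1,3-dioxolane-2,1'-naphthalene] F5.
- Mild deketalization (PPTS, wet acetone) then rejoins the route at 18.

Step 4. Possible failures are incomplete or double exchange on the electron-rich phenoxide and protonation of the arylmagnesium before borylation.
- Fallback: a protecting-group route.
- It sets out from 8: MOMCl/iPr2NEt gives 1,3-diiodo-2-(methoxymethoxy)benzene F6.
- Mono-exchange with iPrMgCl·LiCl at −40 °C and trapping with iPrOBpin gives 2-[3-iodo-2-(methoxymethoxy)phenyl]-4,4,5,5-tetramethyl-1,3,2-dioxaborolane F7.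
- HCl in MeOH removes the acetal, rejoining the route at 10.

## Further compounds

F1 | step 6 | 8-methoxynaphthalen-1-ol | COc1cccc2cccc(O)c12
F2 | step 6 | racemic 4-(4-hydroxy-5-methoxynaphthalen-1-yl)-5-methoxy-3,4-dihydronaphthalen-1(2H)-one | COc1cccc2c1C(c1ccc(O)c3c(OC)cccc13)CCC2=O
F3 | step 6 | (1S,4R)-4-(4-hydroxy-5-methoxynaphthalen-1-yl)-5-methoxy-1,2,3,4-tetrahydronaphthalen-1-ol | COc1cccc2c1[C@@H](c1ccc(O)c3c(OC)cccc13)CC[C@@H]2O
F4 | step 2 | racemic 4-(furan-2-yl)-5-methoxy-3,4-dihydronaphthalen-1(2H)-one | COc1cccc2c1C(c1ccco1)CCC2=O
F5 | step 9 | (4'S)-4'-(4-hydroxy-5-methoxynaphthalen-1-yl)-5'-methoxy-3',4'-dihydro-2'H-spiro[1,3-dioxolane-2,1'-naphthalene] | COc1cccc2c1[C@H](c1ccc(O)c3c(OC)cccc13)CCC21OCCO1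
F6 | step 4 | 1,3-diiodo-2-(methoxymethoxy)benzene | COCOc1c(I)cccc1I
F7 | step 4 | 2-[3-iodo-2-(methoxymethoxy)phenyl]-4,4,5,5-tetramethyl-1,3,2-dioxaborolane | COCOc1c(I)cccc1B1OC(C)(C)C(C)(C)O1
A1 | alternative 1 | 2-{[4-(benzyloxy)-5-methoxynaphthalen-1-yl]methyl}-3-methoxybenzaldehyde | COc1cccc(C=O)c1Cc1ccc(OCc2ccccc2)c2c(OC)cccc12
A2 | alternative 1 | phenyl vinyl sulfone | C=CS(=O)(=O)c1ccccc1
A3 | alternative 1 | (1R,2S,4S)-4-[4-(benzyloxy)-5-methoxynaphthalen-1-yl]-5-methoxy-2-(phenylsulfonyl)-1,2,3,4-tetrahydronaphthalen-1-ol (all-cis) | COc1cccc2c1[C@H](c1ccc(OCc4ccccc4)c3c(OC)cccc13)C[C@H](S(=O)(=O)c1ccccc1)[C@@H]2O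
A4 | alternative 2 | tert-butyl({4-[(3S,6S)-6-[(tert-butyldimethylsilyl)oxy]-1-methoxyocta-1,7-diyn-3-yl]-8-methoxynaphthalen-1-yl}oxy)dimethylsilane | COC#C[C@H](c1ccc(O[Si](C)(C)C(C)(C)C)c2c(OC)cccc12)CC[C@H](O[Si](C)(C)C(C)(C)C)C#C
A5 | alternative 2 | acetylene | C#C
A6 | alternative 2 | bis(tert-butyldimethylsilyl) ether of 19 | COc1cccc2c1[C@H](c1ccc(O[Si](C)(C)C(C)(C)C)c3c(OC)cccc13)CC[C@@H]2O[Si](C)(C)C(C)(C)C
A7 | alternative 3 | 3-methoxy-2-(trimethylsilyl)phenyl trifluoromethanesulfonate | COc1cccc(OS(=O)(=O)C(F)(F)F)c1[Si](C)(C)C
A8 | alternative 3 | 2-[4-(benzyloxy)-5-methoxynaphthalen-1-yl]furan | COc1cccc2c(-c3ccco3)ccc(OCc3ccccc3)c12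
A9 | alternative 3 | 1-[4-(benzyloxy)-5-methoxynaphthalen-1-yl]-8-methoxy-1,4-dihydro-1,4-epoxynaphthalene (racemic; enantiomer leading to 19 drawn) | COc1cccc2c1[C@@]3(c1ccc(OCc4ccccc4)c5c(OC)cccc15)C=C[C@@H]2O3
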